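(The numbers in the tables were generated by integration on assumed constants, noise included.)

At 22 µM, the free catalyst in the south-east run was a small charge against 20 mM of starting material, and that run's target stood still from its first reading, so I first suspected a dead catalyst.

| flask | starting material | partner | second substrate | free catalyst | impurity | added ligand | temperature | remark | time |
|---|---|---|---|---|---|---|---|---|---|
| west | 20 mM | 36 mM | 16 mM | 22 µM | 2.3 µM | 34 µM | 35 °C | run made earlier |  |
| south-east | 20 mM | 36 mM | 64 mM | 22 µM | 2.3 µM | 34 µM | 57 °C | run made earlier |  |
| Friday's | 20 mM | 36.0 mM | 20.0 mM | 22 µM | 2.3 µM | 34 µM |  | at 25 °C until 80 min, from then on at 65 °C | 2.5 h |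
| Sunday's | 20 mM | 36.0 mM | 80.0 mM | 22 µM | 2.3 µM | 34 µM |  | at 25 °C throughout | 2.5 h |

| run | time / min | target / % | starting material / % |
|---|---|---|---|
| west | 10.0 | 84.7 | 16.3 |
| west | 20.0 | 89.6 | 9.1 |
| west | 30.0 | 93.7 | 6.6 |
| west | 40.0 | 94.1 | 5.2 |
| west | 50.0 | 95.5 | 3.6 |
| south-east | 3.00 | 45.8 | 56.2 |
| south-east | 6.00 | 47.4 | 54.7 |
| south-east | 10.0 | 43.8 | 53.5 |
| south-east | 12.0 | 44.6 | 53.9 |
| south-east | 15.0 | 46.4 | 53.8 |

(each reading ± 1 percentage point)



1. which of the two ends with the higher amount of target, in percent of the starting material charged ("neither" if they lie within 2 percentage points) (Friday's / Sunday's / neither)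
2. target at the end, in percent of the starting material charged, Friday's
3. target at the end, in percent of the starting material charged, Sunday's

The west run, with the same catalyst charge, still reached 95.5% of target at 50.0 min, but it ran at 35 °C rather than 57 °C and with 16 mM rather than 64 mM of second substrate, so it cleared nothing. I therefore wrote the balance of the partner, the limiting reagent of the south-east run, Friday's and Sunday's, taking one partner per substrate. If both substrates fall by the same fraction and that fall takes up the whole partner charge, the balance gives 36.0% for Sunday's. I called this ratio, c(partner) divided by c(starting material) plus c(second substrate), the partner coverage. It is 100% for the west run, which kept climbing, and 42.9% for the south-east run, whose five target readings average 45.6%. That nearness made me drop the dead catalyst.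

The gap of 2.7 percentage points stood against a scatter of 1 point per reading, so I did not wave it off. Read through the balance, the south-east readings give a reading of 1.12 for the selectivity factor of starting material over second substrate, at 57 °C. No reading shows that factor at 25 °C, so for my estimate I took the coverage as the low end and the gap as an upward allowance: Friday's 90.0% to 92.7%, Sunday's 36.0% to 38.7%.

Time was the last doubt. Friday's stay at 25 °C lasts 8.00 times the 10.0 min in which the west run gave 84.7%, so I expected the cooler bath to leave enough time.

The forecast gave Friday's, with 92% and 42%: “Both new runs therefore end when the partner is exhausted, and temperature matters little.” Its Sunday's figure lay above my range.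

The simulation gave 90.0% for Friday's and 36.0% for Sunday's, so Friday's ended higher, and the forecast's Sunday's figure stood 6 points too high.

    free catalyst → spent catalyst B (k = 2.00 × 10⁻⁴ min⁻¹, Ea = 97.0 kJ mol⁻¹)
    free catalyst + added ligand ⇌ idle complex (K = 38000 M⁻¹, k = 2700 M⁻¹ min⁻¹, Ea = 46.0 kJ mol⁻¹, ΔH = −13.0 kJ mol⁻¹)
    second substrate + partner + free catalyst → free catalyst + second product (k = 14000 M⁻² s⁻¹, Ea = 19.0 kJ mol⁻¹)
    free catalyst + impurity → spent catalyst A (k = 80000 M⁻¹ s⁻¹, Ea = 24.0 kJ mol⁻¹)
    starting material + partner + free catalyst → free catalyst + target (k = 14000 M⁻² s⁻¹, Ea = 22.0 kJ mol⁻¹)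
    (constants at 25 °C)

In Friday's, both partner steps ran at 25 °C until target stood at 89.5% with partner at 0.575% at the change of temperature, and the end gave 90.0% with partner at 0%. In Sunday's, target stood at 36.0% with partner at 0% by 1.25 h, and it was unchanged at 2.50 h. The two partner steps carry the same constant at 25 °C, 14000 M⁻² s⁻¹, and Sunday's target equals its coverage of 36.0%.

For a neighbour of Sunday's with 50 mM of starting material, the coverage is 27.7%. The computed target there is 27.7%, with partner at 0%.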